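Assumption: (4S)-4-methyloxolan-2-one (8) is bought as the enantiopure catalogue lactone; methyl vinyl ketone and allyl bromide are numbered as starting materials because their carbons end up in the target.

## Retrosynthetic overview

1. The C5 methoxy group goes on last, by α'-hydroxylation and O-methylation of the bicyclic vinylogous ester.
2. The dihydrofuran ring (ring B, O1–C2) is closed by displacement of an activated benzylic carbinol by the enone oxygen. The carbinol comes from joining 3,4,5-trimethoxyphenylmagnesium bromide to a C13 aldehyde (Ar–C2 bond), two fragments of 13 and 16 non-hydrogen atoms.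
3. The cyclohexenone (ring A) is built first, inside the aldehyde fragment, by intramolecular Claisen condensation of a keto-lactone. Its quaternary C3a comes from Michael addition and then allylation of (S)-β-methyl-γ-butyrolactone, the allyl group entering anti to the methyl group.
4. The aryl bromide comes from resorcinol by methylation, ortho-lithiation/oxidation, para-bromination and methylation.
5. Ring order: carbocycle first, oxygen heterocycle second. All stereocentres are set by substrate control from the lactone methyl stereocentre.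

## Route

**Step 1**
Reactants: 1 resorcinol
Product: 2 1,3-dimethoxybenzene
Conditions: Me2SO4, K2CO3, acetone, reflux
Reagents that add atoms: dimethyl sulfate, COS(=O)(=O)OC
Why: Williamson O-methylation of both phenols; no stereocentre is involved.

**Step 2**
Reactants: 2 1,3-dimethoxybenzene
Product: 5 2,6-dimethoxyphenol, via 2,6-dimethoxyphenyllithium 3 (not isolated), via dimethyl (2,6-dimethoxyphenyl)boronate 4 (not isolated)
Conditions: n-BuLi, THF, 0 → 23 °C; B(OMe)3, −78 → 23 °C; then AcOH, 30% H2O2, 0 °C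
Reagents that add atoms: hydrogen peroxide, OO
Why: Directed ortho-metalation occurs at C2 between the two methoxy groups, and borylation followed by peroxide oxidation puts the third oxygen there.

**Step 3**
Reactants: 5 2,6-dimethoxyphenol
Product: 6 4-bromo-2,6-dimethoxyphenol
Conditions: NBS, MeCN, −20 → 23 °C
Reagents that add atoms: N-bromosuccinimide, O=C1CCC(=O)N1Br
Why: Electrophilic aromatic bromination goes para to the free hydroxyl, the only activated position that is not blocked.

**Step 4**
Reactants: 6 4-bromo-2,6-dimethoxyphenol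
Product: 7 5-bromo-1,2,3-trimethoxybenzene
Conditions: MeI, K2CO3, acetone, reflux
Reagents that add atoms: iodomethane, CI
Why: Williamson O-methylation of the remaining phenol.

**Step 5**
Reactants: 8 (4S)-4-methyloxolan-2-one; 9 but-3-en-2-one (methyl vinyl ketone)
Product: 11 (3S,4S)-3-[3-(tert-butyldimethylsilyloxy)but-2-en-1-yl]-4-methyloxolan-2-one (side chain trans to methyl, enol ether E/Z mixture), via silyl ketene acetal 10 (not isolated)
Conditions: LiN(i-Pr)2, THF, −78 °C; TBSCl, DMPU; then 9, TBSOTf (5 mol %), CH2Cl2, −78 °C; Et3N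
Reagents that add atoms: tert-butyldimethylsilyl chloride, CC(C)(C)[Si](C)(C)Cl
Why: Mukaiyama–Michael addition of the lactone silyl ketene acetal with silyl transfer gives the 1,4-adduct with its ketone masked as the silyl enol ether; the new bond forms anti to the 4-methyl group (this centre is re-set in step 6).

**Step 6**
Reactants: 11 silyl enol ether lactone; 12 allyl bromide
Product: 14 (3S,4S)-3-allyl-4-methyl-3-(3-oxobutyl)oxolan-2-one (allyl trans to methyl), via allylated silyl enol ether 13 (not isolated)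
Conditions: LiN(i-Pr)2, THF, −78 °C; 12, DMPU, −78 → −20 °C; then 1 M HCl, THF, 23 °C
Reagents that add atoms: none
Why: In this lactone enolate alkylation allyl bromide approaches the face opposite the adjacent methyl group, which sets the quaternary centre (C3a of the target); the acidic quench hydrolyses the silyl enol ether to the methyl ketone.

**Step 7**
Reactants: 14 keto-lactone
Product: 16 (6S)-6-allyl-6-[(2S)-1-hydroxypropan-2-yl]-3-methoxycyclohex-2-en-1-one, via potassium dione enolate 15 (not isolated)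
Conditions: KOt-Bu (1.1 equiv), THF, 0 → 23 °C; then Me2SO4, DMPU, 0 °C; basic work-up, used crude
Reagents that add atoms: dimethyl sulfate, COS(=O)(=O)OC
Why: Intramolecular Claisen (Dieckmann-type) acylation of the methyl ketone enolate by the lactone carbonyl closes the six-membered 1,3-dione and releases the primary alcohol, and the dione enolate is then O-methylated at its unhindered oxygen; both stereocentres are untouched.

**Step 8**
Reactants: 16 hydroxy vinylogous ester
Product: 17 (2S)-2-[(1S)-1-allyl-4-methoxy-2-oxocyclohex-3-en-1-yl]propanal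
Conditions: (n-Pr4N)RuO4 (5 mol %), N-methylmorpholine N-oxide, 4 Å MS, CH2Cl2, 23 °C
Reagents that add atoms: none
Why: Ley–Griffith oxidation of the primary alcohol under neutral conditions spares the alkene and the enol ether and does not epimerise the α-stereocentre.

**Step 9**
Reactants: 7 5-bromo-1,2,3-trimethoxybenzene; 17 aldehyde
Product: 19 (6S)-6-allyl-6-[(1R,2S)-1-hydroxy-1-(3,4,5-trimethoxyphenyl)propan-2-yl]-3-methoxycyclohex-2-en-1-one, via aryl Grignard reagent 18 (not isolated)
Conditions: Mg, THF, reflux; add to 17, THF, −78 °C; H2O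
Reagents that add atoms: none
Why: Grignard 1,2-addition to the aldehyde, much faster than attack on the hindered vinylogous-ester carbonyl, joins the two fragments; Felkin–Anh control (attack anti to the quaternary carbon) gives mainly the (1R) carbinol.

**Step 10**
Reactants: 19 benzylic carbinol
Product: 21 (2S,3S,3aS)-3a-allyl-3-methyl-2-(3,4,5-trimethoxyphenyl)-3,3a,4,5-tetrahydro-1-benzofuran-6(2H)-one, via benzylic mesylate 20 (not isolated)
Conditions: MsCl, Et3N, CH2Cl2, −20 → 23 °C
Reagents that add atoms: none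
Why: The mesylate is displaced by the enone carbonyl oxygen in a 5-exo neighbouring-group cyclisation with inversion at C2 (a benzylic-cation pathway also favours the 2,3-trans ring), and chloride then demethylates the alkoxy-oxocarbenium to the vinylogous ester.

**Step 11**
Reactants: 21 bicyclic vinylogous ester
Product: 22 (2S,3S,3aR,5R)-3a-allyl-5-hydroxy-3-methyl-2-(3,4,5-trimethoxyphenyl)-3,3a,4,5-tetrahydro-1-benzofuran-6(2H)-one
Conditions: KN(SiMe3)2, THF, −78 °C; 2-(phenylsulfonyl)-3-phenyloxaziridine, −78 °C; AcOH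
Reagents that add atoms: 2-(phenylsulfonyl)-3-phenyloxaziridine, O=S(=O)(c1ccccc1)N1OC1c1ccccc1
Why: Kinetic α'-deprotonation and Davis enolate oxidation; the oxidant attacks C5 anti to the pseudo-axial 3a-allyl group, giving the 5R alcohol.

**Step 12**
Reactants: 22 α-hydroxy ketone
Product: 23 (2S,3S,3aR,5R)-3a-allyl-5-methoxy-3-methyl-2-(3,4,5-trimethoxyphenyl)-3,3a,4,5-tetrahydro-1-benzofuran-6(2H)-one (target)
Conditions: MeI, Ag2O, MeCN, 40 °C, dark
Reagents that add atoms: iodomethane, CI
Why: Purdie O-methylation under non-basic conditions keeps the α-ketol stereocentre intact.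

## Compound list

1 | resorcinol | Oc1cccc(O)c1 | starting material
2 | 1,3-dimethoxybenzene | COc1cccc(OC)c1 | intermediate
3 | 2,6-dimethoxyphenyllithium | COc1cccc(OC)c1[Li] | intermediate
4 | dimethyl (2,6-dimethoxyphenyl)boronate | COB(OC)c1c(OC)cccc1OC | intermediate
5 | 2,6-dimethoxyphenol | COc1cccc(OC)c1O | intermediate
6 | 4-bromo-2,6-dimethoxyphenol | COc1cc(Br)cc(OC)c1O | intermediate
7 | 5-bromo-1,2,3-trimethoxybenzene | COc1cc(Br)cc(OC)c1OC | intermediate
8 | (4S)-4-methyloxolan-2-one | C[C@H]1CC(=O)OC1 | starting material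
9 | but-3-en-2-one | CC(=O)C=C | starting material
10 | tert-butyl(dimethyl){[(4S)-4-methyl-4,5-dihydrofuran-2-yl]oxy}silane | C[C@@H]1COC(O[Si](C)(C)C(C)(C)C)=C1 | intermediate
11 | (3S,4S)-3-[3-(tert-butyldimethylsilyloxy)but-2-en-1-yl]-4-methyloxolan-2-one | CC(O[Si](C)(C)C(C)(C)C)=CC[C@H]1[C@H](C)COC1=O | intermediate
12 | allyl bromide | C=CCBr | starting material
13 | (3R,4S)-3-allyl-3-[3-(tert-butyldimethylsilyloxy)but-2-en-1-yl]-4-methyloxolan-2-one | C=CC[C@@]1(CC=C(C)O[Si](C)(C)C(C)(C)C)[C@H](C)COC1=O | intermediate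
14 | (3S,4S)-3-allyl-4-methyl-3-(3-oxobutyl)oxolan-2-one | C=CC[C@@]1(CCC(C)=O)[C@H](C)COC1=O | intermediate
15 | potassium enolate of (4S)-4-allyl-4-[(2S)-1-hydroxypropan-2-yl]cyclohexane-1,3-dione | C=CC[C@@]1(CCC([O-])=CC1=O)[C@H](C)CO.[K+] | intermediate
16 | (6S)-6-allyl-6-[(2S)-1-hydroxypropan-2-yl]-3-methoxycyclohex-2-en-1-one | C=CC[C@@]1(CCC(OC)=CC1=O)[C@H](C)CO | intermediate
17 | (2S)-2-[(1S)-1-allyl-4-methoxy-2-oxocyclohex-3-en-1-yl]propanal | C=CC[C@@]1(CCC(OC)=CC1=O)[C@H](C)C=O | intermediate
18 | (3,4,5-trimethoxyphenyl)magnesium bromide | COc1cc([Mg]Br)cc(OC)c1OC | intermediate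
19 | (6S)-6-allyl-6-[(1R,2S)-1-hydroxy-1-(3,4,5-trimethoxyphenyl)propan-2-yl]-3-methoxycyclohex-2-en-1-one | C=CC[C@@]1(CCC(OC)=CC1=O)[C@H](C)[C@@H](O)c1cc(OC)c(OC)c(OC)c1 | intermediate
20 | (1R,2S)-2-[(1S)-1-allyl-4-methoxy-2-oxocyclohex-3-en-1-yl]-1-(3,4,5-trimethoxyphenyl)propyl methanesulfonate | C=CC[C@@]1(CCC(OC)=CC1=O)[C@H](C)[C@@H](OS(C)(=O)=O)c1cc(OC)c(OC)c(OC)c1 | intermediate
21 | (2S,3S,3aS)-3a-allyl-3-methyl-2-(3,4,5-trimethoxyphenyl)-3,3a,4,5-tetrahydro-1-benzofuran-6(2H)-one | C=CC[C@]12CCC(=O)C=C1O[C@H](c1cc(OC)c(OC)c(OC)c1)[C@H]2C | intermediate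
22 | (2S,3S,3aR,5R)-3a-allyl-5-hydroxy-3-methyl-2-(3,4,5-trimethoxyphenyl)-3,3a,4,5-tetrahydro-1-benzofuran-6(2H)-one | C=CC[C@]12C[C@@H](O)C(=O)C=C1O[C@H](c1cc(OC)c(OC)c(OC)c1)[C@H]2C | intermediate
23 | (2S,3S,3aR,5R)-3a-allyl-5-methoxy-3-methyl-2-(3,4,5-trimethoxyphenyl)-3,3a,4,5-tetrahydro-1-benzofuran-6(2H)-one | C=CC[C@]12C[C@@H](OC)C(=O)C=C1O[C@H](c1cc(OC)c(OC)c(OC)c1)[C@H]2C | target

## Step count and risks

Total step count: 12. Longest linear sequence: 8 steps (steps 5–12 from lactone 8; the arene line, steps 1–4 then 9–12, is equally long).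

**Step 5 (Mukaiyama–Michael addition).** Risks are polymerisation of 9, C-silylation of the lactone enolate and 1,2-addition. The fallback brings in the oxobutyl chain as a ketal-protected alkyl halide, sets out from 8 and comes back at 14. Deprotonation of 8 with LiN(i-Pr)2 and alkylation with 2-(2-bromoethyl)-2-methyl-1,3-dioxolane in THF/DMPU gives (3S,4S)-4-methyl-3-[2-(2-methyl-1,3-dioxolan-2-yl)ethyl]oxolan-2-one F1. A second enolisation and allyl bromide 12, again anti to the methyl group, give (3S,4S)-3-allyl-4-methyl-3-[2-(2-methyl-1,3-dioxolan-2-yl)ethyl]oxolan-2-one F2. Aqueous HCl in THF removes the dioxolane and delivers 14.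

**Step 7 (Claisen cyclisation and O-methylation with the alcohol unprotected).** Risks are methylation of the alkoxide and acid-triggered closure of 16 onto its own enone. The fallback protects the alcohol, sets out from 14 and comes back at 17. Cyclisation with 2.2 equiv KOt-Bu and silylation of the released alkoxide in the same flask with Et3SiCl gives (4S)-4-allyl-4-[(2S)-1-(triethylsilyloxy)propan-2-yl]cyclohexane-1,3-dione F3. O-Methylation (Me2SO4, K2CO3, acetone) gives (6S)-6-allyl-3-methoxy-6-[(2S)-1-(triethylsilyloxy)propan-2-yl]cyclohex-2-en-1-one F4. Direct Swern oxidation of the primary triethylsilyl ether ((COCl)2, DMSO, CH2Cl2, −78 °C; Et3N) gives aldehyde 17.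

**Step 10 (mesylate cyclisation).** Risks are elimination to the styrene and partial loss of the trans selectivity through the benzylic cation. The fallback sets C2 by reduction and closes the ring with retention, sets out from 19 and comes back at 21. Oxidation with Dess–Martin periodinane/NaHCO3 gives (6S)-6-allyl-3-methoxy-6-[(2S)-1-oxo-1-(3,4,5-trimethoxyphenyl)propan-2-yl]cyclohex-2-en-1-one F5. Felkin–Anh reduction with LiAlH(Ot-Bu)3 in THF at −78 °C gives (6S)-6-allyl-6-[(1S,2S)-1-hydroxy-1-(3,4,5-trimethoxyphenyl)propan-2-yl]-3-methoxycyclohex-2-en-1-one F6. Pyridinium p-toluenesulfonate in benzene at 50 °C then closes the ring by vinylogous transesterification, with the C2–O bond untouched, to give 21.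

## Further compounds

F1 | step 5 | (3S,4S)-4-methyl-3-[2-(2-methyl-1,3-dioxolan-2-yl)ethyl]oxolan-2-one | CC1(CC[C@H]2[C@H](C)COC2=O)OCCO1
F2 | step 5 | (3S,4S)-3-allyl-4-methyl-3-[2-(2-methyl-1,3-dioxolan-2-yl)ethyl]oxolan-2-one | C=CC[C@@]1(CCC2(C)OCCO2)[C@H](C)COC1=O
F3 | step 7 | (4S)-4-allyl-4-[(2S)-1-(triethylsilyloxy)propan-2-yl]cyclohexane-1,3-dione | C=CC[C@@]1(CCC(=O)CC1=O)[C@H](C)CO[Si](CC)(CC)CC
F4 | step 7 | (6S)-6-allyl-3-methoxy-6-[(2S)-1-(triethylsilyloxy)propan-2-yl]cyclohex-2-en-1-one | C=CC[C@@]1(CCC(OC)=CC1=O)[C@H](C)CO[Si](CC)(CC)CC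
F5 | step 10 | (6S)-6-allyl-3-methoxy-6-[(2S)-1-oxo-1-(3,4,5-trimethoxyphenyl)propan-2-yl]cyclohex-2-en-1-one | C=CC[C@@]1(CCC(OC)=CC1=O)[C@H](C)C(=O)c1cc(OC)c(OC)c(OC)c1
F6 | step 10 | (6S)-6-allyl-6-[(1S,2S)-1-hydroxy-1-(3,4,5-trimethoxyphenyl)propan-2-yl]-3-methoxycyclohex-2-en-1-one | C=CC[C@@]1(CCC(OC)=CC1=O)[C@H](C)[C@H](O)c1cc(OC)c(OC)c(OC)c1
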